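The pitfall in this flask is to count the charge of free catalyst as the catalyst that works.

| flask | starting material | reagent | free catalyst | impurity | remark |
|---|---|---|---|---|---|
| dusk | 1.5 M | 1.35 M | 100 mM | 23 mM | run made earlier |
| winter | 1.5 M | 1.35 M | 160 mM | 23 mM | run made earlier |
| flask | 1.5 M | 1.35 M | 75 mM | 23 mM |  |

- dusk (time / h: target / %, starting material / %): 0.833: 2.7, 93.9; 1.33: 4.6, 91.6; 2.00: 7.6, 88.3; 2.50: 10.8, 86.1; 4.00: 17.3, 79.0; 6.00: 27.4, 69.7; 10.0: 45.4, 52.8
- winter (time / h: target / %, starting material / %): 0.500: 1.3, 92.9; 1.33: 9.5, 85.4; 2.50: 19.7, 75.6; 4.00: 31.9, 63.3; 6.00: 46.9, 48.2; 8.00: 59.8, 36.3; 10.0: 70.0, 25.2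

(standard deviation of a reading: 0.5 percentage points)

1. apparent order in free catalyst when 30 % of the starting material are converted (percent change of the rate of making target for one percent more free catalyst charged)
2. apparent order in reagent when 30 % of the starting material are converted (percent change of the rate of making target for one percent more reagent charged)

What do the runs say about catalyst? Over a like stretch of starting material, 86.1 % down to 52.8 % in the dusk run and 85.4 % down to 48.2 % in the winter run, the readings put the winter run's rate of making target at 1.74 times the dusk run's, on 1.60 times the catalyst. Read as one power, that is an order of 1.17.

What could give more than first order? Suppose the impurity, 23 mM in each run, takes its equal in catalyst out. The working amounts c(free catalyst) − c(impurity) of the winter and dusk runs then stand in a ratio of 1.78, close to the rate reading.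

And the order at a given charge? Solve both ends. Take the rate as in step with the working amount, with c(impurity) held fixed. Far above c(impurity), one percent more catalyst is then one percent more working catalyst, so the order is one. Just above it, the same addition multiplies a small remainder, so the order climbs. Joined, the order is the inverse of the working share, c(free catalyst) − c(impurity) over c(free catalyst). In this flask that share is 69.3 %, so I reckon an order of 1.44.

But doesn't a plain power fit two runs equally well? Yes, one ratio cannot separate them. They part at this flask, where a plain power stays at 1.17. I commit to the share.

And reagent? No run changes its charge, so any number is a guess.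

The forecast gives 1.4 for catalyst (1.2 to 1.55) and 0.15 for reagent (0 to 0.45), with the words “It fits the impurity titrating catalyst”.

The flask gives 1.4 for catalyst and 0.34 for reagent, which is higher than the forecast's value and inside its range.

    starting material + catalyst intermediate B → catalyst intermediate C (k = 0.260 /M/min)
    catalyst intermediate C ⇌ catalyst intermediate D (K = 0.430, k = 0.130 /min)
    free catalyst + impurity → spent catalyst (k = 19.0 /M/min)
    catalyst intermediate D → free catalyst + target (k = 0.110 /min)
    reagent + free catalyst → catalyst intermediate A (k = 0.0730 /M/min)
    catalyst intermediate A ⇌ catalyst intermediate B (K = 51.0, k = 0.100 /min)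

At the start of this flask, free catalyst goes to reagent at 0.23 of the rate at which it goes to impurity. Counted against the working share 69.3 %, catalyst intermediate C in this flask at 8.00 h, the resting state and the largest form on the working round, holds 43.6 % of the working catalyst, and free catalyst holds 22.1 %.

The runs are calculated on assumed constants; noise was put on by code.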